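The ring is numbered C1 (ketone), C2 (CH2OH), C3, C4, C5 (quaternary), C6 (enol-ester arm), C7 (acetonyl arm). The plan rests on the C1(=O)–C2(CH2OH)=C3 enone segment of the seven-membered carbocycle. C2 and C3 are a two-carbon insert between the ketone carbon C1 and C4, and the CH2OH carbon is an ester carbon on C2.
Late disconnections: the Z-enol ester comes from a C6 terminal alkyne and 3-methylbut-2-enoic acid (Ru, anti-Markovnikov), the acetonyl group from a C7 allyl group (Wacker), the cis C6/C7 relation from kinetic enolate protonation, and CH2OH from CO2Me.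
Key disconnection: C1–C2 and C3–C4 lead back to a cyclopentanone (ring atoms C1, C7, C6, C5, C4), used as its pyrrolidine enamine, and methyl propiolate. The old C1–C4 bond is the one that breaks.
Cyclopentanone: the C5 homoprenyl chain and the C6 arm are cis in the target, so the quaternary centre is made last, by methyl cuprate addition anti to the C6 alkynyl group. C6 and C7 come from anti alkynylation and anti allylation of (S)-4-homoprenylcyclopentenone, itself made from (S)-4-silyloxycyclopentenone.
Ring order: the five-membered ring is purchased, a transient cyclobutene is fused to it, and the seven-membered ring forms when the shared bond opens.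

Key step: step 6

Remark (assumption and convention): both antipodes of 4-(tert-butyldimethylsilyloxy)cyclopent-2-enone are taken to be catalogue compounds and the (S) form is used; target numbering is kept for all ring carbons, and β means the ring face that carries the C6 substituent (in the target the C5 homoprenyl chain and the C6 and C7 arms are β, and the C5 methyl is α).

Step 1
Reactants: 1 (S)-4-(tert-butyldimethylsilyloxy)cyclopent-2-en-1-one; 2 5-bromo-2-methylpent-2-ene
Product: 5 (S)-4-(4-methylpent-3-enyl)cyclopent-2-en-1-one, via Grignard reagent 3 (not isolated), via trans silyloxy ketone 4 (not isolated)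
Conditions: 2, Mg, THF, rt; CuBr·SMe2 (15 mol%), 1, THF, −78 → −40 °C; aq NH4Cl; crude 4, DBU, CH2Cl2, 0 °C
Reagents that add atoms: none
Why: Copper-catalysed 1,4-addition of the Grignard reagent should take place on the enone face opposite the C6 silyloxy group (sets C5 with the chain α), and DBU then expels the β-silyloxy group by E1cB elimination, so the purchased stereocentre is handed on to C5.

Step 2
Reactants: 5 (S)-4-(4-methylpent-3-enyl)cyclopent-2-en-1-one; 6 (triisopropylsilyl)acetylene
Product: 9 trans-4-(4-methylpent-3-enyl)-3-[(triisopropylsilyl)ethynyl]-1-(trimethylsilyloxy)cyclopentene (alkynyl β at C6; chain α at C5), via lithium acetylide 7 (not isolated), via alkynylzinc bromide 8 (not isolated)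
Conditions: 6, n-BuLi, THF, −78 → 0 °C; ZnBr2, 0 °C; Et2O, −40 °C, 5, TMSOTf; Et3N, cold aq NaHCO3; used crude
Reagents that add atoms: trimethylsilyl trifluoromethanesulfonate, C[Si](C)(C)OS(=O)(=O)C(F)(F)F
Why: This is the silyl-triflate-promoted conjugate addition of an alkynylzinc halide to a cyclic enone, in which the acetylide should attack C6 anti to the neighbouring C5 chain (sets C6 with the alkynyl group β) while O-silylation stores the C1=C7 enolate regiochemistry.

Step 3
Reactants: 9 trans-4-(4-methylpent-3-enyl)-3-[(triisopropylsilyl)ethynyl]-1-(trimethylsilyloxy)cyclopentene; 10 allyl iodide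
Product: 12 (2S,3R,4S)-2-allyl-4-(4-methylpent-3-enyl)-3-[(triisopropylsilyl)ethynyl]cyclopentanone (allyl α; alkynyl β; chain α), via lithium enolate 11 (not isolated)
Conditions: MeLi, THF, 0 °C; −78 °C, 10, DMPU, → −30 °C; aq NH4Cl
Reagents that add atoms: none
Why: Cleavage of the trimethylsilyl enol ether with MeLi releases the regiodefined lithium enolate, and its SN2 alkylation by allyl iodide should occur anti to the adjacent C6 alkynyl group (sets C7 with allyl α, trans, which is also the more stable arrangement).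

Step 4
Reactants: 12 (2S,3R,4S)-2-allyl-4-(4-methylpent-3-enyl)-3-[(triisopropylsilyl)ethynyl]cyclopentanone
Product: 14 (4S,5S)-5-allyl-3-(4-methylpent-3-enyl)-4-[(triisopropylsilyl)ethynyl]cyclopent-2-en-1-one, via kinetic lithium enolate 13 (not isolated)
Conditions: LDA, THF, −78 °C; PhS(Cl)=N-t-Bu, −78 °C; aq NaHCO3
Reagents that add atoms: none
Why: LDA removes a proton from the unsubstituted C4 methylene under kinetic control, and the enolate is dehydrogenated by the sulfinimidoyl chloride (Mukaiyama dehydrogenation, attack at sulfur then syn elimination of the C5 hydrogen), which erases the relay centre C5 and leaves C6 and C7 untouched.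

Step 5
Reactants: 14 (4S,5S)-5-allyl-3-(4-methylpent-3-enyl)-4-[(triisopropylsilyl)ethynyl]cyclopent-2-en-1-one
Product: 16 (2S,3S,4R)-2-allyl-4-methyl-4-(4-methylpent-3-enyl)-3-[(triisopropylsilyl)ethynyl]cyclopentanone, via silyl enol ether 15 (not isolated)
Conditions: MeLi, CuI, Et2O, 0 °C; −78 °C, TMSCl, 14, → −30 °C; then 1 M HCl, THF, 0 °C
Reagents that add atoms: lithium dimethylcuprate (from MeLi and CuI), [Li+].C[Cu-]C
Why: The TMSCl-accelerated conjugate addition of lithium dimethylcuprate to the β-substituted cyclopentenone should deliver methyl to C5 on the face opposite the vicinal C6 alkynyl group, so the quaternary centre is set with methyl α and homoprenyl β (cis to the alkynyl group, as the target requires), and mild acid frees the ketone.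

Step 6
Reactants: 16 (2S,3S,4R)-2-allyl-4-methyl-4-(4-methylpent-3-enyl)-3-[(triisopropylsilyl)ethynyl]cyclopentanone; 17 methyl propiolate; 18 pyrrolidine
Product: 22 methyl (5R,6S,7S)-7-allyl-5-methyl-5-(4-methylpent-3-enyl)-1-oxo-6-[(triisopropylsilyl)ethynyl]cyclohept-2-ene-2-carboxylate (target numbering), via enamine 19 (not isolated), via aminocyclobutene 20 (not isolated), via dienamino ester 21 (not isolated)
Conditions: 18 (5 equiv), TsOH·H2O (5 mol%), PhMe, reflux, Dean–Stark; evaporate; 17 (1.5 equiv), PhMe, 0 → 90 °C; 1 M HCl–THF, 0 °C → rt; used crude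
Reagents that add atoms: water, O
Why: Condensation of 16 with 18 puts the enamine double bond between C1 and the unsubstituted C4, because the C1=C7 isomer would force the allyl group into the plane of the pyrrolidine ring, and any of that isomer drains back through the iminium ion. The nucleophilic C4 adds to the unsubstituted terminus of 17 (polarity-matched, forms C3–C4) and the allenolate carbon C2 then closes on the iminium carbon C1 (forms C1–C2), a stepwise (2+2) closure of the four-membered ring that can only give the cis-fused bicyclo[3.2.0]heptene 20. In 20 the donor nitrogen on C1 and the acceptor ester on C2 weaken the shared C1–C4 bond, which breaks on warming in a 4π ring opening; as strict conrotation would lead to a strained E,Z-cycloheptadiene, the opening is expected to have zwitterionic character and to relax by rotation about the push–pull bond to the all-cis dienamino ester 21, so the seven-membered ring arises by ring enlargement and not by end-to-end cyclisation. The closest known reaction type is the two-carbon ring enlargement of cyclic ketone enamines with acetylenic esters. No lasting stereocentre is made: the two bridgehead centres of 20 disappear in 21, C5 and C6 are not involved, and C7 stays in its more stable trans arrangement under the iminium–enamine exchange. Aqueous acid protonates the dienamine terminus C4, hydrolyses the conjugated iminium ion to 22 and holds the released 18 as its salt so that it cannot add to C3, and 22 is carried on crude because it can tautomerise to the C1 enol with a C3=C4 bond.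

Step 7
Reactants: 22 methyl (5R,6S,7S)-7-allyl-5-methyl-5-(4-methylpent-3-enyl)-1-oxo-6-[(triisopropylsilyl)ethynyl]cyclohept-2-ene-2-carboxylate
Product: 23 (5R,6S,7S)-7-allyl-2-(hydroxymethyl)-5-methyl-5-(4-methylpent-3-enyl)-6-[(triisopropylsilyl)ethynyl]cyclohept-2-en-1-ol (C1 epimers)
Conditions: DIBAL-H (4.5 equiv), CH2Cl2, −78 → −20 °C; aq potassium sodium tartrate
Reagents that add atoms: none
Why: DIBAL-H should deliver hydride in the 1,2 sense to both the ketone and the ester carbonyl (aluminium hydride reduction of an enone ester), with the C2=C3 bond, the silylalkyne and the isolated alkenes inert at low temperature, and the new C1 carbinol centre does not matter because step 9 removes it.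

Step 8
Reactants: 23 (5R,6S,7S)-7-allyl-2-(hydroxymethyl)-5-methyl-5-(4-methylpent-3-enyl)-6-[(triisopropylsilyl)ethynyl]cyclohept-2-en-1-ol
Product: 24 (5R,6S,7S)-7-allyl-2-[(tert-butyldimethylsilyloxy)methyl]-5-methyl-5-(4-methylpent-3-enyl)-6-[(triisopropylsilyl)ethynyl]cyclohept-2-en-1-ol (C1 epimers)
Conditions: TBSCl (1.05 equiv), imidazole, CH2Cl2, −20 → 0 °C
Reagents that add atoms: tert-butyldimethylsilyl chloride, CC(C)(C)[Si](C)(C)Cl
Why: Selective silylation should take the unhindered primary allylic hydroxyl in preference to the secondary C1 hydroxyl, which is flanked by the substituted C7 and C2.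

Step 9
Reactants: 24 (5R,6S,7S)-7-allyl-2-[(tert-butyldimethylsilyloxy)methyl]-5-methyl-5-(4-methylpent-3-enyl)-6-[(triisopropylsilyl)ethynyl]cyclohept-2-en-1-ol
Product: 25 (5R,6S,7S)-7-allyl-2-[(tert-butyldimethylsilyloxy)methyl]-5-methyl-5-(4-methylpent-3-enyl)-6-[(triisopropylsilyl)ethynyl]cyclohept-2-en-1-one
Conditions: Dess–Martin periodinane, CH2Cl2, 0 °C → rt
Reagents that add atoms: none
Why: Dess–Martin oxidation converts both C1 epimers of the secondary allylic alcohol into the one enone under mild conditions that spare the silyl groups, the alkenes and C7.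

Step 10
Reactants: 25 (5R,6S,7S)-7-allyl-2-[(tert-butyldimethylsilyloxy)methyl]-5-methyl-5-(4-methylpent-3-enyl)-6-[(triisopropylsilyl)ethynyl]cyclohept-2-en-1-one
Product: 27 (5R,6S,7R)-7-allyl-2-[(tert-butyldimethylsilyloxy)methyl]-5-methyl-5-(4-methylpent-3-enyl)-6-[(triisopropylsilyl)ethynyl]cyclohept-2-en-1-one, via lithium dienolate 26 (not isolated)
Conditions: LDA (1.2 equiv), THF, −78 °C; 2,6-di-tert-butyl-4-methylphenol in THF, −78 °C; aq NH4Cl
Reagents that add atoms: none
Why: Kinetic α′-deprotonation at C7 gives the cross-conjugated dienolate, in which the C6 alkynyl group should turn pseudoaxial on the β face to avoid allylic strain against the C7 allyl group, so the bulky phenol protonates C7 from the open α face and pushes the allyl group onto the β face (kinetic enolate protonation, contra-thermodynamic epimerisation).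

Step 11
Reactants: 27 (5R,6S,7R)-7-allyl-2-[(tert-butyldimethylsilyloxy)methyl]-5-methyl-5-(4-methylpent-3-enyl)-6-[(triisopropylsilyl)ethynyl]cyclohept-2-en-1-one
Product: 28 (5R,6S,7R)-2-[(tert-butyldimethylsilyloxy)methyl]-5-methyl-5-(4-methylpent-3-enyl)-7-(2-oxopropyl)-6-[(triisopropylsilyl)ethynyl]cyclohept-2-en-1-one
Conditions: PdCl2 (10 mol%), CuCl (1 equiv), O2 (1 atm), DMF–H2O (7:1), rt
Reagents that add atoms: water, O
Why: The Tsuji–Wacker oxidation is selective for the monosubstituted alkene (Markovnikov attack of water gives the methyl ketone), since the trisubstituted alkene, the electron-poor enone and the bulky silyl-capped alkyne bind PdCl2 poorly, and the mildly acidic medium should not enolise C7 at a useful rate.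

Step 12
Reactants: 28 (5R,6S,7R)-2-[(tert-butyldimethylsilyloxy)methyl]-5-methyl-5-(4-methylpent-3-enyl)-7-(2-oxopropyl)-6-[(triisopropylsilyl)ethynyl]cyclohept-2-en-1-one
Product: 29 (5R,6S,7R)-6-ethynyl-2-(hydroxymethyl)-5-methyl-5-(4-methylpent-3-enyl)-7-(2-oxopropyl)cyclohept-2-en-1-one
Conditions: Bu4NF–AcOH (1:1, 3 equiv), THF, 0 °C → rt
Reagents that add atoms: none
Why: Fluoride cleaves both the C(sp)–Si and the O–Si bond, and the acetic acid buffer keeps the medium from enolising C7 or starting an aldol reaction of the 1,4-diketone.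

Step 13
Reactants: 29 (5R,6S,7R)-6-ethynyl-2-(hydroxymethyl)-5-methyl-5-(4-methylpent-3-enyl)-7-(2-oxopropyl)cyclohept-2-en-1-one
Product: 30 (5R,6S,7R)-6-ethynyl-5-methyl-5-(4-methylpent-3-enyl)-7-(2-oxopropyl)-2-[(triethylsilyloxy)methyl]cyclohept-2-en-1-one
Conditions: TESCl, imidazole, CH2Cl2, 0 °C
Reagents that add atoms: triethylsilyl chloride, CC[Si](Cl)(CC)CC
Why: Standard silylation of the only hydroxyl group keeps the allylic alcohol away from the ruthenium catalyst and from acyl transfer by the enol ester made in the next step.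

Step 14
Reactants: 30 (5R,6S,7R)-6-ethynyl-5-methyl-5-(4-methylpent-3-enyl)-7-(2-oxopropyl)-2-[(triethylsilyloxy)methyl]cyclohept-2-en-1-one; 31 3-methylbut-2-enoic acid
Product: 32 (Z)-2-[(5R,6S,7R)-5-methyl-5-(4-methylpent-3-enyl)-1-oxo-7-(2-oxopropyl)-2-[(triethylsilyloxy)methyl]cyclohept-2-en-6-yl]ethenyl 3-methylbut-2-enoate
Conditions: 31 (1.2 equiv), Ru(η3-CH2C(CH3)CH2)2(Ph2P(CH2)4PPh2) (3 mol%), PhMe, 50 °C
Reagents that add atoms: none
Why: In this ruthenium-catalysed anti-Markovnikov hydro-acyloxylation the terminal alkyne rearranges to a ruthenium vinylidene, the carboxylate attacks its electrophilic α-carbon and protonolysis releases the Z-alk-1-enyl ester by net trans addition, with no base present that could touch C7.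

Step 15
Reactants: 32 (Z)-2-[(5R,6S,7R)-5-methyl-5-(4-methylpent-3-enyl)-1-oxo-7-(2-oxopropyl)-2-[(triethylsilyloxy)methyl]cyclohept-2-en-6-yl]ethenyl 3-methylbut-2-enoate
Product: 33 (Z)-2-[(5R,6S,7R)-2-(hydroxymethyl)-5-methyl-5-(4-methylpent-3-enyl)-1-oxo-7-(2-oxopropyl)cyclohept-2-en-6-yl]ethenyl 3-methylbut-2-enoate (CNP0247522.4)
Conditions: HF·pyridine, pyridine, THF, 0 °C
Reagents that add atoms: none
Why: Pyridine-buffered HF·pyridine removes the labile triethylsilyl ether without hydrolysing the enol ester or epimerising C7, which should give the target.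

Compound list
1 | (S)-4-(tert-butyldimethylsilyloxy)cyclopent-2-en-1-one | O=C1C=C[C@@H](O[Si](C)(C)C(C)(C)C)C1 | starting material
2 | 5-bromo-2-methylpent-2-ene | CC(C)=CCCBr | starting material
3 | 4-methylpent-3-enylmagnesium bromide | CC(C)=CCC[Mg]Br | intermediate
4 | (3S,4S)-4-(tert-butyldimethylsilyloxy)-3-(4-methylpent-3-enyl)cyclopentanone (trans) | O=C1C[C@H](CCC=C(C)C)[C@@H](O[Si](C)(C)C(C)(C)C)C1 | intermediate
5 | (S)-4-(4-methylpent-3-enyl)cyclopent-2-en-1-one | O=C1C=C[C@@H](CCC=C(C)C)C1 | intermediate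
6 | (triisopropylsilyl)acetylene | C#C[Si](C(C)C)(C(C)C)C(C)C | starting material
7 | lithium (triisopropylsilyl)acetylide | [Li]C#C[Si](C(C)C)(C(C)C)C(C)C | intermediate
8 | [(triisopropylsilyl)ethynyl]zinc bromide | Br[Zn]C#C[Si](C(C)C)(C(C)C)C(C)C | intermediate
9 | trans-4-(4-methylpent-3-enyl)-3-[(triisopropylsilyl)ethynyl]-1-(trimethylsilyloxy)cyclopentene (enol ether C1=C7, alkynyl β, chain α) | C[Si](C)(C)OC1=C[C@H](C#C[Si](C(C)C)(C(C)C)C(C)C)[C@@H](CCC=C(C)C)C1 | intermediate
10 | allyl iodide | C=CCI | starting material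
11 | lithium enolate (C1=C7) from 9 | [Li]OC1=C[C@H](C#C[Si](C(C)C)(C(C)C)C(C)C)[C@@H](CCC=C(C)C)C1 | intermediate
12 | (2S,3R,4S)-2-allyl-4-(4-methylpent-3-enyl)-3-[(triisopropylsilyl)ethynyl]cyclopentanone (all trans) | C=CC[C@@H]1C(=O)C[C@H](CCC=C(C)C)[C@H]1C#C[Si](C(C)C)(C(C)C)C(C)C | intermediate
13 | kinetic lithium enolate (C1=C4) of 12 | C=CC[C@@H]1C(O[Li])=C[C@H](CCC=C(C)C)[C@H]1C#C[Si](C(C)C)(C(C)C)C(C)C | intermediate
14 | (4S,5S)-5-allyl-3-(4-methylpent-3-enyl)-4-[(triisopropylsilyl)ethynyl]cyclopent-2-en-1-one | C=CC[C@@H]1C(=O)C=C(CCC=C(C)C)[C@H]1C#C[Si](C(C)C)(C(C)C)C(C)C | intermediate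
15 | trimethylsilyl enol ether (C1=C4) of 16 | C=CC[C@@H]1C(O[Si](C)(C)C)=C[C@@](C)(CCC=C(C)C)[C@H]1C#C[Si](C(C)C)(C(C)C)C(C)C | intermediate
16 | (2S,3S,4R)-2-allyl-4-methyl-4-(4-methylpent-3-enyl)-3-[(triisopropylsilyl)ethynyl]cyclopentanone (allyl α, alkynyl β, homoprenyl β, methyl α) | C=CC[C@@H]1C(=O)C[C@@](C)(CCC=C(C)C)[C@H]1C#C[Si](C(C)C)(C(C)C)C(C)C | intermediate
17 | methyl propiolate | C#CC(=O)OC | starting material
18 | pyrrolidine | C1CCNC1 | starting material
19 | pyrrolidine enamine (C1=C4) of 16 | C=CC[C@@H]1C(N2CCCC2)=C[C@@](C)(CCC=C(C)C)[C@H]1C#C[Si](C(C)C)(C(C)C)C(C)C | intermediate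
20 | cis-fused 1-pyrrolidinylbicyclo[3.2.0]hept-6-ene-7-carboxylate (drawn for addition on the face opposite the allyl group; either face leads to 21) | C=CC[C@@H]1[C@@]2(N3CCCC3)C(C(=O)OC)=C[C@H]2[C@@](C)(CCC=C(C)C)[C@H]1C#C[Si](C(C)C)(C(C)C)C(C)C | intermediate
21 | methyl 1-pyrrolidinylcyclohepta-1,3-diene-2-carboxylate with the C5, C6 and C7 substituents of 16 (target numbering) | C=CC[C@@H]1C(N2CCCC2)=C(C(=O)OC)C=C[C@@](C)(CCC=C(C)C)[C@H]1C#C[Si](C(C)C)(C(C)C)C(C)C | intermediate
22 | methyl (5R,6S,7S)-7-allyl-5-methyl-5-(4-methylpent-3-enyl)-1-oxo-6-[(triisopropylsilyl)ethynyl]cyclohept-2-ene-2-carboxylate | C=CC[C@@H]1C(=O)C(C(=O)OC)=CC[C@@](C)(CCC=C(C)C)[C@H]1C#C[Si](C(C)C)(C(C)C)C(C)C | intermediate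
23 | (5R,6S,7S)-7-allyl-2-(hydroxymethyl)-5-methyl-5-(4-methylpent-3-enyl)-6-[(triisopropylsilyl)ethynyl]cyclohept-2-en-1-ol (C1 epimers) | C=CC[C@@H]1C(O)C(CO)=CC[C@@](C)(CCC=C(C)C)[C@H]1C#C[Si](C(C)C)(C(C)C)C(C)C | intermediate
24 | primary tert-butyldimethylsilyl ether of 23 (C1 epimers) | C=CC[C@@H]1C(O)C(CO[Si](C)(C)C(C)(C)C)=CC[C@@](C)(CCC=C(C)C)[C@H]1C#C[Si](C(C)C)(C(C)C)C(C)C | intermediate
25 | (5R,6S,7S)-7-allyl-2-[(tert-butyldimethylsilyloxy)methyl]-5-methyl-5-(4-methylpent-3-enyl)-6-[(triisopropylsilyl)ethynyl]cyclohept-2-en-1-one (C6/C7 trans) | C=CC[C@@H]1C(=O)C(CO[Si](C)(C)C(C)(C)C)=CC[C@@](C)(CCC=C(C)C)[C@H]1C#C[Si](C(C)C)(C(C)C)C(C)C | intermediate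
26 | cross-conjugated lithium dienolate (C1=C7) of 25 | C=CCC1=C(O[Li])C(CO[Si](C)(C)C(C)(C)C)=CC[C@@](C)(CCC=C(C)C)[C@H]1C#C[Si](C(C)C)(C(C)C)C(C)C | intermediate
27 | (5R,6S,7R)-7-allyl-2-[(tert-butyldimethylsilyloxy)methyl]-5-methyl-5-(4-methylpent-3-enyl)-6-[(triisopropylsilyl)ethynyl]cyclohept-2-en-1-one (C6/C7 cis) | C=CC[C@H]1C(=O)C(CO[Si](C)(C)C(C)(C)C)=CC[C@@](C)(CCC=C(C)C)[C@H]1C#C[Si](C(C)C)(C(C)C)C(C)C | intermediate
28 | (5R,6S,7R)-2-[(tert-butyldimethylsilyloxy)methyl]-5-methyl-5-(4-methylpent-3-enyl)-7-(2-oxopropyl)-6-[(triisopropylsilyl)ethynyl]cyclohept-2-en-1-one | CC(=O)C[C@H]1C(=O)C(CO[Si](C)(C)C(C)(C)C)=CC[C@@](C)(CCC=C(C)C)[C@H]1C#C[Si](C(C)C)(C(C)C)C(C)C | intermediate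
29 | (5R,6S,7R)-6-ethynyl-2-(hydroxymethyl)-5-methyl-5-(4-methylpent-3-enyl)-7-(2-oxopropyl)cyclohept-2-en-1-one | CC(=O)C[C@H]1C(=O)C(CO)=CC[C@@](C)(CCC=C(C)C)[C@H]1C#C | intermediate
30 | triethylsilyl ether of 29 | CC(=O)C[C@H]1C(=O)C(CO[Si](CC)(CC)CC)=CC[C@@](C)(CCC=C(C)C)[C@H]1C#C | intermediate
31 | 3-methylbut-2-enoic acid | CC(C)=CC(=O)O | starting material
32 | triethylsilyl ether of the target (Z-enol ester) | CC(=O)C[C@H]1C(=O)C(CO[Si](CC)(CC)CC)=CC[C@@](C)(CCC=C(C)C)[C@H]1/C=C\OC(=O)C=C(C)C | intermediate
33 | (Z)-2-[(5R,6S,7R)-2-(hydroxymethyl)-5-methyl-5-(4-methylpent-3-enyl)-1-oxo-7-(2-oxopropyl)cyclohept-2-en-6-yl]ethenyl 3-methylbut-2-enoate (CNP0247522.4) | CC(=O)C[C@H]1C(=O)C(CO)=CC[C@@](C)(CCC=C(C)C)[C@H]1/C=C\OC(=O)C=C(C)C | target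

Total step count: 15. Longest linear sequence: 15 steps, from 1.

Steps most likely to fail

Step 6 (key step).
- Risks: condensation at the hindered carbonyl may be slow or incomplete, and attack of the neopentyl carbon C4 on the alkynoate may be slow. Proton transfer within the zwitterion may also give an open-chain Michael-type adduct in place of four-membered ring closure.
- Fallback: the nucleophile changes from an enamine to a silyl enol ether, and the activation changes from thermal to Lewis acid. The fallback sets out from 15, which is isolated in step 5 by leaving out the acid treatment.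
- With 17 and EtAlCl2 (or TiCl4) in CH2Cl2 at −78 °C, the known (2+2) cycloaddition of silyl enol ethers with propiolates should give the silyloxy cyclobutene ester F1.
- Dilute HCl in THF removes the tertiary trimethylsilyl ether to give the cyclobutenol ester F2.
- A catalytic amount of DBU at 0 °C then triggers the oxyanion-driven opening of the C1–C4 bond, and an acidic quench brings the material back to the route at 22.

Step 7.
- Risks: 22 may tautomerise to its C1 enol with a C3=C4 bond before or during the reduction, after which DIBAL-H only deprotonates it. Hydride may also be delivered to C3 in the conjugate sense.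
- Fallback: the ester carbon is given up and the hydroxymethyl carbon is brought in from formaldehyde. The fallback sets out from 22 (either tautomer).
- Krapcho demethoxycarbonylation (LiCl, wet DMSO, 120 °C) followed by DBU equilibration should give the conjugated cycloheptenone F3.
- A Morita–Baylis–Hillman reaction with aqueous formaldehyde (PBu3 or DMAP, THF) should give the 2-(hydroxymethyl)cycloheptenone F4.
- TBSCl and imidazole bring it back to the route at 25.

Step 10.
- Risks: γ-deprotonation at C4 may compete and lead to loss of silyloxide. Diisopropylamine may return its proton to the enolate, and the slim alkynyl group may discriminate poorly between the two faces.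
- Fallback: kinetic control is replaced by thermodynamic control with recycling. The fallback sets out from 25.
- A catalytic amount of DBU in toluene at rt establishes the equilibrium between 25 and 27. Chromatography separates 27, recovered 25 is resubmitted, and the route is rejoined at 27.
- This fallback makes no new compound (F0).

Further compounds
F1 | step 6 | cis-fused methyl 1-(trimethylsilyloxy)bicyclo[3.2.0]hept-6-ene-7-carboxylate with the substituents of 16 | C=CC[C@@H]1[C@@]2(O[Si](C)(C)C)C(C(=O)OC)=C[C@H]2[C@@](C)(CCC=C(C)C)[C@H]1C#C[Si](C(C)C)(C(C)C)C(C)C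
F2 | step 6 | cis-fused methyl 1-hydroxybicyclo[3.2.0]hept-6-ene-7-carboxylate with the substituents of 16 | C=CC[C@@H]1[C@@]2(O)C(C(=O)OC)=C[C@H]2[C@@](C)(CCC=C(C)C)[C@H]1C#C[Si](C(C)C)(C(C)C)C(C)C
F3 | step 7 | (5R,6S,7S)-7-allyl-5-methyl-5-(4-methylpent-3-enyl)-6-[(triisopropylsilyl)ethynyl]cyclohept-2-en-1-one | C=CC[C@@H]1C(=O)C=CC[C@@](C)(CCC=C(C)C)[C@H]1C#C[Si](C(C)C)(C(C)C)C(C)C
F4 | step 7 | (5R,6S,7S)-7-allyl-2-(hydroxymethyl)-5-methyl-5-(4-methylpent-3-enyl)-6-[(triisopropylsilyl)ethynyl]cyclohept-2-en-1-one | C=CC[C@@H]1C(=O)C(CO)=CC[C@@](C)(CCC=C(C)C)[C@H]1C#C[Si](C(C)C)(C(C)C)C(C)C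
F0 | step 10 | none | none
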